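Ring B is a 1,2,3,4-tetrasubstituted resorcinol: O2′ lies between C1′ (bonded to chroman C3) and C3′ (pyran C4), and O4′ is meta to O2′ and next to C3′. This is the substitution pattern that a ketene C=O and an ynol ether leave behind, and because O4′ is formed as a silyl ether only O2′ can become the pyran oxygen.
The target comes from its 7-O-MOM/4′-O-TIPS ether, whose 2,2-dimethyl-2H-pyran (O on C2′, CMe2, CH=CH on C3′) is the oxa-6π valence tautomer of a vinyl o-quinone methide, i.e. of a 2′-phenol with CH(OMe)–CH=CMe2 on C3′.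
That phenol ring (C1′–C6′) is disconnected completely: C2′(–O), C5′, C6′ and C1′ come from a vinylketene (photo-Wolff of an α′-diazo enone on chroman C3), C3′ and C4′–O from a siloxyalkyne that carries the C5 unit ([2+2], 4π opening, 6π closure).
The diazo enone comes from (R)-chroman-3-ylmethanol (C3 by Ir-catalysed asymmetric hydrogenation of the 2H-chromene allylic alcohol, C6-prenyl by Stille coupling), made from 5-bromo-2,4-dihydroxybenzaldehyde and acrolein; the siloxyalkyne comes from prenal and ethynylmagnesium bromide.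
Ring order: A (purchased), C (oxa-Michael/aldol), B (benzannulation), pyran (oxa-6π, last); B and the pyran form in one flask.

Key step: step 11

Remark: locants follow isoflavan numbering (chroman O1–C8a, ring B C1′–C6′); Chr = (3R)-7-(methoxymethoxy)-6-(3-methylbut-2-en-1-yl)chroman-3-yl; compounds 1, 3, 7, 9, 14 and 15 are taken as purchasable; in step 4 the ligand antipode meant is the one that delivers the R centre.

Step 1
Reactants: 1 5-bromo-2,4-dihydroxybenzaldehyde
Product: 2 5-bromo-2-hydroxy-4-(methoxymethoxy)benzaldehyde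
Conditions: MOMCl (1.05 equiv), K2CO3, acetone, 0 °C → rt
Reagents that add atoms: chloromethyl methyl ether, COCCl
Why: Williamson-type O-alkylation; the 2-OH is held in a hydrogen bond to the aldehyde and the 4-OH is the more acidic one, so only O4 should be alkoxymethylated.

Step 2
Reactants: 2 5-bromo-2-hydroxy-4-(methoxymethoxy)benzaldehyde; 3 acrolein
Product: 4 6-bromo-7-(methoxymethoxy)-2H-chromene-3-carbaldehyde
Conditions: K2CO3, 1,4-dioxane, reflux
Reagents that add atoms: none
Why: Oxa-Michael addition of the phenoxide to acrolein, intramolecular aldol reaction and dehydration (chromene annulation of salicylaldehydes) should close ring C; acetal and aryl bromide are inert to carbonate.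

Step 3
Reactants: 4 6-bromo-7-(methoxymethoxy)-2H-chromene-3-carbaldehyde
Product: 5 [6-bromo-7-(methoxymethoxy)-2H-chromen-3-yl]methanol
Conditions: NaBH4, CeCl3·7H2O, MeOH, 0 °C
Reagents that add atoms: none
Why: Luche 1,2-reduction of the enal to the allylic alcohol, without action on C=C, aryl bromide or acetal.

Step 4
Reactants: 5 [6-bromo-7-(methoxymethoxy)-2H-chromen-3-yl]methanol
Product: 6 (R)-[6-bromo-7-(methoxymethoxy)chroman-3-yl]methanol
Conditions: H2 (50 bar), [Ir(cod)(chiral phosphinooxazoline)]BArF (1 mol %), CH2Cl2, rt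
Reagents that add atoms: none
Why: Iridium-catalysed asymmetric hydrogenation of a trisubstituted, aryl-conjugated allylic alcohol; the chiral P,N ligand decides which face of C3=C4 takes up hydrogen and so sets C3 as R, and the homogeneous catalyst should leave aryl bromide and acetal alone.

Step 5
Reactants: 6 (R)-[6-bromo-7-(methoxymethoxy)chroman-3-yl]methanol; 7 tributyl(3-methylbut-2-en-1-yl)stannane
Product: 8 (R)-[7-(methoxymethoxy)-6-(3-methylbut-2-en-1-yl)chroman-3-yl]methanol
Conditions: Pd(PPh3)4 (5 mol %), DMF, 100 °C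
Reagents that add atoms: none
Why: Stille coupling; the allylic stannane should bond through its unsubstituted CH2 terminus and give the linear prenyl group at C6, and the free alcohol needs no protection.

Step 6
Reactants: 8 (R)-[7-(methoxymethoxy)-6-(3-methylbut-2-en-1-yl)chroman-3-yl]methanol; 9 1-(triphenylphosphoranylidene)propan-2-one
Product: 11 (R,E)-4-[7-(methoxymethoxy)-6-(3-methylbut-2-en-1-yl)chroman-3-yl]but-3-en-2-one, via aldehyde 10 (not isolated)
Conditions: Dess–Martin periodinane, pyridine, CH2Cl2, 0 °C → rt; then 9 (2 equiv), rt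
Reagents that add atoms: none
Why: Dess–Martin oxidation followed in the same flask by E-selective Wittig olefination with a stabilised ylide, so that the enolisable β-aryloxy aldehyde 10 is consumed under near-neutral conditions and C3 should be kept.

Step 7
Reactants: 11 (R,E)-4-[7-(methoxymethoxy)-6-(3-methylbut-2-en-1-yl)chroman-3-yl]but-3-en-2-one
Product: 13 (R,E)-1-diazo-4-[7-(methoxymethoxy)-6-(3-methylbut-2-en-1-yl)chroman-3-yl]but-3-en-2-one, via trifluoroacetyl diketone 12 (not isolated)
Conditions: LiHMDS, THF, −78 °C; CF3CO2CH2CF3; aq HCl work-up; then MsN3, Et3N, H2O (1 equiv), MeCN, rt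
Reagents that add atoms: methanesulfonyl azide, CS(=O)(=O)N=[N+]=[N-] (source of the N2 unit of 13); 2,2,2-trifluoroethyl trifluoroacetate, O=C(OCC(F)(F)F)C(F)(F)F (its CF3CO group is present only in 12)
Why: Detrifluoroacetylative diazo transfer: the kinetic methyl enolate is C-trifluoroacetylated (Claisen condensation) and the activated methylene takes the diazo group from mesyl azide with loss of the trifluoroacetyl group, while the γ-hydrogen at C3 is not removed under kinetic conditions.

Step 8
Reactants: 14 3-methylbut-2-enal; 15 ethynylmagnesium bromide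
Product: 16 rac-5-methylhex-4-en-1-yn-3-ol
Conditions: THF, −78 → 0 °C; H2O work-up
Reagents that add atoms: none
Why: 1,2-Addition of an alkynyl Grignard reagent to the enal; the carbinol centre forms racemic and needs no control because it becomes sp2 in step 11.

Step 9
Reactants: 16 rac-5-methylhex-4-en-1-yn-3-ol
Product: 17 rac-3-methoxy-5-methylhex-4-en-1-yne
Conditions: NaH (1.05 equiv), MeI, THF, 0 °C → rt
Reagents that add atoms: iodomethane, CI
Why: Williamson ether synthesis on the sodium alkoxide; the much less acidic alkyne C–H is left.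

Step 10
Reactants: 17 rac-3-methoxy-5-methylhex-4-en-1-yne
Product: 19 rac-triisopropyl[(3-methoxy-5-methylhex-4-en-1-yn-1-yl)oxy]silane, via lithium ynolate 18 (not isolated)
Conditions: n-BuLi, THF, −78 °C; LiOOt-Bu (from t-BuOOH and LiHMDS), −78 → 0 °C; TIPSOTf, −78 → 0 °C
Reagents that add atoms: tert-butyl hydroperoxide (used as its lithium salt), CC(C)(C)OO; triisopropylsilyl trifluoromethanesulfonate, CC(C)[Si](OS(=O)(=O)C(F)(F)F)(C(C)C)C(C)C
Why: Oxidation of the lithium acetylide by lithium tert-butyl peroxide to the ynolate and O-silylation (acetylide-to-ynolate oxidation as used for 1-siloxyalkynes); the bulky silyl triflate should react at oxygen and not at carbon.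

Step 11
Reactants: 13 (R,E)-1-diazo-4-[7-(methoxymethoxy)-6-(3-methylbut-2-en-1-yl)chroman-3-yl]but-3-en-2-one; 19 rac-triisopropyl[(3-methoxy-5-methylhex-4-en-1-yn-1-yl)oxy]silane (1.5 equiv)
Product: 25 (3R)-3-{2,2-dimethyl-5-[(triisopropylsilyl)oxy]-2H-chromen-8-yl}-7-(methoxymethoxy)-6-(3-methylbut-2-en-1-yl)chroman, via vinylketene 20 (not isolated), via vinylcyclobutenone 21 (not isolated), via dienylketene 22 (not isolated), via benzannulated phenol 23 (not isolated), via o-quinone methide 24 (not isolated)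
Conditions: hν (300 nm), ClCH2CH2Cl (degassed), rt; then 80 °C, dark
Reagents that add atoms: none
Why: Proposed new method: photochemical Wolff rearrangement of 13 gives vinylketene 20, which adds [2+2] to the electron-rich alkyne 19 (its nucleophilic carbon bonds to the ketene carbonyl carbon) to give 21; on heating, 4π ring opening to 22, 6π-electrocyclization and tautomerization build ring B as phenol 23, whose benzylic and allylic methyl ether, flanked by the new OH and the OTIPS group, loses methanol to give the vinyl o-quinone methide 24, and 24 closes to the pyran of 25. The closest known reaction types are the vinylketene–siloxyalkyne benzannulation of α′-diazo enones (Danheiser benzannulation, photochemical variant) for ring B and the benzannulation/o-quinone methide/electrocyclization cascade of Fischer carbene complexes with alkenyl propargyl ethers for the pyran; what is new is their union on an ynol ether that carries the propargylic leaving group. Ring B closes by thermal 6π-electrocyclization of the dienylketene (C2′–C1′ bond) and the pyran, last, by thermal oxa-6π-electrocyclization of the o-quinone methide (O–CMe2 bond). No stereocentre is created: the carbinol carbon of 19, C4 of 21 and the sp3 carbon of the dienone all end sp2, so all diastereomers and the E/Z photoisomers of the enone converge on 25, and C3 of the chroman never becomes part of a π system. The step needs regiocontrol in ring B, which the polarization of the ynol ether secures (O4′ next to C3′, O2′ between C1′ and C3′); regiocontrol in the pyran closure, which is secured because O4′ is a silyl ether and only O2′ can be a quinone methide oxygen; and chemoselectivity of the ketene for the ynol ether over the two trisubstituted alkenes.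

Step 12
Reactants: 25 (3R)-3-{2,2-dimethyl-5-[(triisopropylsilyl)oxy]-2H-chromen-8-yl}-7-(methoxymethoxy)-6-(3-methylbut-2-en-1-yl)chroman
Product: 27 (3R)-3-{2,2-dimethyl-5-[(triisopropylsilyl)oxy]-2H-chromen-8-yl}-6-(3-methylbut-2-en-1-yl)chroman-7-ol, via trimethylsilyl ether 26 (not isolated)
Conditions: TMSOTf, 2,2′-bipyridyl, CH2Cl2, 0 °C → rt; then H2O
Reagents that add atoms: trimethylsilyl trifluoromethanesulfonate, C[Si](C)(C)OS(=O)(=O)C(F)(F)F (its Me3Si group is present only in 26; 27 gains no heavy atom)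
Why: Silyl triflate/bipyridyl cleavage of an aromatic methoxymethyl ether to the aryl TMS ether, hydrolysed at work-up; no free Brønsted acid is present, so the prenyl group ortho to the new phenol, the chromene and the TIPS ether should survive.

Step 13
Reactants: 27 (3R)-3-{2,2-dimethyl-5-[(triisopropylsilyl)oxy]-2H-chromen-8-yl}-6-(3-methylbut-2-en-1-yl)chroman-7-ol
Product: 28 (3R)-3-(5-hydroxy-2,2-dimethyl-2H-chromen-8-yl)-6-(3-methylbut-2-en-1-yl)chroman-7-ol (target, CNP0332706.1)
Conditions: TBAF, AcOH, THF, 0 °C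
Reagents that add atoms: none
Why: Fluoride-induced cleavage of the aryl silyl ether, buffered with acetic acid so that the phenols are not left as phenoxides; alkenes and the C3 centre are untouched.

Compound list
1 | 5-bromo-2,4-dihydroxybenzaldehyde | O=Cc1cc(Br)c(O)cc1O | starting material
2 | 5-bromo-2-hydroxy-4-(methoxymethoxy)benzaldehyde | COCOc1cc(O)c(C=O)cc1Br | intermediate
3 | acrolein (prop-2-enal) | C=CC=O | starting material
4 | 6-bromo-7-(methoxymethoxy)-2H-chromene-3-carbaldehyde | O=CC1=Cc2cc(Br)c(OCOC)cc2OC1 | intermediate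
5 | [6-bromo-7-(methoxymethoxy)-2H-chromen-3-yl]methanol | OCC1=Cc2cc(Br)c(OCOC)cc2OC1 | intermediate
6 | (R)-[6-bromo-7-(methoxymethoxy)chroman-3-yl]methanol | OC[C@@H]1COc2cc(OCOC)c(Br)cc2C1 | intermediate
7 | tributyl(3-methylbut-2-en-1-yl)stannane | CCCC[Sn](CCCC)(CCCC)CC=C(C)C | starting material
8 | (R)-[7-(methoxymethoxy)-6-(3-methylbut-2-en-1-yl)chroman-3-yl]methanol | OC[C@@H]1COc2cc(OCOC)c(CC=C(C)C)cc2C1 | intermediate
9 | 1-(triphenylphosphoranylidene)propan-2-one | CC(=O)C=P(c1ccccc1)(c1ccccc1)c1ccccc1 | starting material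
10 | (S)-7-(methoxymethoxy)-6-(3-methylbut-2-en-1-yl)chroman-3-carbaldehyde (formed in the flask; same spatial arrangement at C3 as 8) | O=C[C@@H]1COc2cc(OCOC)c(CC=C(C)C)cc2C1 | intermediate
11 | (E)-4-Chr-but-3-en-2-one | CC(=O)/C=C/[C@@H]1COc2cc(OCOC)c(CC=C(C)C)cc2C1 | intermediate
12 | (E)-1,1,1-trifluoro-6-Chr-hex-5-ene-2,4-dione (formed in the flask) | O=C(CC(=O)/C=C/[C@@H]1COc2cc(OCOC)c(CC=C(C)C)cc2C1)C(F)(F)F | intermediate
13 | (E)-1-diazo-4-Chr-but-3-en-2-one | [N-]=[N+]=CC(=O)/C=C/[C@@H]1COc2cc(OCOC)c(CC=C(C)C)cc2C1 | intermediate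
14 | 3-methylbut-2-enal (prenal) | CC(C)=CC=O | starting material
15 | ethynylmagnesium bromide | C#C[Mg]Br | starting material
16 | rac-5-methylhex-4-en-1-yn-3-ol | CC(C)=CC(O)C#C | intermediate
17 | rac-3-methoxy-5-methylhex-4-en-1-yne | CC(C)=CC(OC)C#C | intermediate
18 | lithium 3-methoxy-5-methylhex-4-en-1-yn-1-olate (formed in the flask) | CC(C)=CC(OC)C#C[O-].[Li+] | intermediate
19 | rac-triisopropyl[(3-methoxy-5-methylhex-4-en-1-yn-1-yl)oxy]silane | CC(C)=CC(OC)C#CO[Si](C(C)C)(C(C)C)C(C)C | intermediate
20 | vinylketene (E)-4-Chr-buta-1,3-dien-1-one (formed in the flask) | O=C=C/C=C/[C@@H]1COc2cc(OCOC)c(CC=C(C)C)cc2C1 | intermediate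
21 | vinylcyclobutenone 2-(1-methoxy-3-methylbut-2-en-1-yl)-4-[(E)-2-Chr-ethenyl]-3-[(triisopropylsilyl)oxy]cyclobut-2-en-1-one, epimers at C4 and at the carbinol carbon (formed in the flask) | COC(C=C(C)C)C1=C(O[Si](C(C)C)(C(C)C)C(C)C)C(/C=C/[C@@H]2COc3cc(OCOC)c(CC=C(C)C)cc3C2)C1=O | intermediate
22 | dienylketene 2-(1-methoxy-3-methylbut-2-en-1-yl)-6-Chr-3-[(triisopropylsilyl)oxy]hexa-1,3,5-trien-1-one, C2 and C5 cis about C3=C4, 5E (formed in the flask) | O=C=C(C(OC)C=C(C)C)\C(O[Si](C(C)C)(C(C)C)C(C)C)=C/C=C/[C@@H]1COc2cc(OCOC)c(CC=C(C)C)cc2C1 | intermediate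
23 | 6-Chr-2-(1-methoxy-3-methylbut-2-en-1-yl)-3-[(triisopropylsilyl)oxy]phenol, both epimers at the carbinol carbon (formed in the flask) | CC(C)=CC(OC)c1c(O)c(ccc1O[Si](C(C)C)(C(C)C)C(C)C)[C@@H]2COc3cc(OCOC)c(CC=C(C)C)cc3C2 | intermediate
24 | o-quinone methide 6-Chr-2-(3-methylbut-2-en-1-ylidene)-3-[(triisopropylsilyl)oxy]cyclohexa-3,5-dien-1-one (formed in the flask) | CC(C)=CC=C1C(=O)C(=CC=C1O[Si](C(C)C)(C(C)C)C(C)C)[C@@H]2COc3cc(OCOC)c(CC=C(C)C)cc3C2 | intermediate
25 | (3R)-3-{2,2-dimethyl-5-[(triisopropylsilyl)oxy]-2H-chromen-8-yl}-7-(methoxymethoxy)-6-(3-methylbut-2-en-1-yl)chroman | CC(C)=CCc1cc2c(cc1OCOC)OC[C@@H](c1ccc(O[Si](C(C)C)(C(C)C)C(C)C)c3c1OC(C)(C)C=C3)C2 | intermediate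
26 | (3R)-3-{2,2-dimethyl-5-[(triisopropylsilyl)oxy]-2H-chromen-8-yl}-6-(3-methylbut-2-en-1-yl)-7-[(trimethylsilyl)oxy]chroman (formed in the flask) | CC(C)=CCc1cc2c(cc1O[Si](C)(C)C)OC[C@@H](c1ccc(O[Si](C(C)C)(C(C)C)C(C)C)c3c1OC(C)(C)C=C3)C2 | intermediate
27 | (3R)-3-{2,2-dimethyl-5-[(triisopropylsilyl)oxy]-2H-chromen-8-yl}-6-(3-methylbut-2-en-1-yl)chroman-7-ol | CC(C)=CCc1cc2c(cc1O)OC[C@@H](c1ccc(O[Si](C(C)C)(C(C)C)C(C)C)c3c1OC(C)(C)C=C3)C2 | intermediate
28 | (3R)-3-(5-hydroxy-2,2-dimethyl-2H-chromen-8-yl)-6-(3-methylbut-2-en-1-yl)chroman-7-ol | CC(C)=CCc1cc2c(cc1O)OC[C@@H](c1ccc(O)c3c1OC(C)(C)C=C3)C2 | target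

Total step count: 13. Longest linear sequence: 10 steps (steps 1–7, 11, 12, 13); the alkyne branch (steps 8–10) joins at step 11.

Steps most likely to fail:

First, step 11 (Proposed new method). What may go wrong: cycloaddition of ketene 20 to the α-branched ynol ether may be slower than ketene dimerization or acylation of phenol already formed; the propargylic methoxy group of 19 may ionize before the cycloaddition; methanol set free may add to ketene intermediates. The fallback uses known chemistry, sets out from 13 and comes back at 25. Compound 13 is irradiated and heated as above, but with triisopropyl[(5-methylhex-4-en-1-yn-1-yl)oxy]silane F1, a siloxyalkyne with a primary alkyl group of the kind for which this benzannulation is established (F1 from purchased ethyl 4-methylpent-3-enoate by Kowalski ynolate homologation and silylation with TIPSCl). Through ketene 20, the 2-prenyl vinylcyclobutenone F2 and the dienylketene F3 this should give the 3′-prenyl resorcinol mono-TIPS ether F4, which is isolated. The pyran is then closed in a separate operation by DDQ-mediated dehydrogenative cyclization of the o-prenylphenol (DDQ, benzene, rt), a known chromene synthesis that runs through the same o-quinone methide 24 and gives 25. The free 2′-OH should direct hydride abstraction to the 3′-prenyl group and not to the C6-prenyl group.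

Second, step 10. What may go wrong: β-elimination of methoxide from ynolate 18, and acid-induced ionization of the propargylic ether of 19 during isolation. The fallback sets out from 16 and comes back at o-quinone methide 24 inside step 11, and so at 25. The methylation is left out: 16 is deprotonated twice (n-BuLi, 2 equiv) and the acetylide is oxidized with LiOOt-Bu to dilithium 5-methylhex-4-en-1-yne-1,3-bis(olate) F5, in which the β-oxygen is an alkoxide and cannot leave. Both oxygens are then silylated with TIPSOTf to give triisopropyl({5-methyl-1-[(triisopropylsilyl)oxy]hex-4-en-1-yn-3-yl}oxy)silane F6, purified only by filtration through base-washed silica. Under the conditions of step 11, F6 and 13 should give, through ketene 20, the vinylcyclobutenone F7 and the dienylketene F8, the phenol F9, which loses triisopropylsilanol in place of methanol and gives 24.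

Third, step 4. What may go wrong: weak discrimination of the two faces of C3=C4 (both C3 substituents are CH2–O groups), allylic C–O hydrogenolysis, or isomerization of the allylic alcohol to the aldehyde. The fallback sets out from 4 and comes back at 6. Pinnick oxidation of 4 (NaClO2, NaH2PO4, 2-methylbut-2-ene) gives 6-bromo-7-(methoxymethoxy)-2H-chromene-3-carboxylic acid F10. Carboxylate-directed asymmetric hydrogenation (Ir–spiro phosphine-oxazoline or Ru–diphosphine catalyst, H2, MeOH, Et3N), a reaction type established for 2H-chromene-3-carboxylic acids, gives (S)-6-bromo-7-(methoxymethoxy)chroman-3-carboxylic acid F11. Reduction with BH3·THF, which spares the aryl bromide, gives 6.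

Further compounds
F1 | step 11 | triisopropyl[(5-methylhex-4-en-1-yn-1-yl)oxy]silane | CC(C)=CCC#CO[Si](C(C)C)(C(C)C)C(C)C
F2 | step 11 | 2-(3-methylbut-2-en-1-yl)-4-[(E)-2-Chr-ethenyl]-3-[(triisopropylsilyl)oxy]cyclobut-2-en-1-one | CC(C)=CCC1=C(O[Si](C(C)C)(C(C)C)C(C)C)C(/C=C/[C@@H]2COc3cc(OCOC)c(CC=C(C)C)cc3C2)C1=O
F3 | step 11 | 2-(3-methylbut-2-en-1-yl)-6-Chr-3-[(triisopropylsilyl)oxy]hexa-1,3,5-trien-1-one | O=C=C(CC=C(C)C)\C(O[Si](C(C)C)(C(C)C)C(C)C)=C/C=C/[C@@H]1COc2cc(OCOC)c(CC=C(C)C)cc2C1
F4 | step 11 | 6-Chr-2-(3-methylbut-2-en-1-yl)-3-[(triisopropylsilyl)oxy]phenol | CC(C)=CCc1c(O)c(ccc1O[Si](C(C)C)(C(C)C)C(C)C)[C@@H]2COc3cc(OCOC)c(CC=C(C)C)cc3C2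
F5 | step 10 | dilithium 5-methylhex-4-en-1-yne-1,3-bis(olate) | CC(C)=CC([O-])C#C[O-].[Li+].[Li+]
F6 | step 10 | triisopropyl({5-methyl-1-[(triisopropylsilyl)oxy]hex-4-en-1-yn-3-yl}oxy)silane | CC(C)=CC(O[Si](C(C)C)(C(C)C)C(C)C)C#CO[Si](C(C)C)(C(C)C)C(C)C
F7 | step 10 | 2-{3-methyl-1-[(triisopropylsilyl)oxy]but-2-en-1-yl}-4-[(E)-2-Chr-ethenyl]-3-[(triisopropylsilyl)oxy]cyclobut-2-en-1-one | CC(C)=CC(O[Si](C(C)C)(C(C)C)C(C)C)C1=C(O[Si](C(C)C)(C(C)C)C(C)C)C(/C=C/[C@@H]2COc3cc(OCOC)c(CC=C(C)C)cc3C2)C1=O
F8 | step 10 | 2-{3-methyl-1-[(triisopropylsilyl)oxy]but-2-en-1-yl}-6-Chr-3-[(triisopropylsilyl)oxy]hexa-1,3,5-trien-1-one | O=C=C(C(O[Si](C(C)C)(C(C)C)C(C)C)C=C(C)C)\C(O[Si](C(C)C)(C(C)C)C(C)C)=C/C=C/[C@@H]1COc2cc(OCOC)c(CC=C(C)C)cc2C1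
F9 | step 10 | 6-Chr-2-{3-methyl-1-[(triisopropylsilyl)oxy]but-2-en-1-yl}-3-[(triisopropylsilyl)oxy]phenol | CC(C)=CC(O[Si](C(C)C)(C(C)C)C(C)C)c1c(O)c(ccc1O[Si](C(C)C)(C(C)C)C(C)C)[C@@H]2COc3cc(OCOC)c(CC=C(C)C)cc3C2
F10 | step 4 | 6-bromo-7-(methoxymethoxy)-2H-chromene-3-carboxylic acid | OC(=O)C1=Cc2cc(Br)c(OCOC)cc2OC1
F11 | step 4 | (S)-6-bromo-7-(methoxymethoxy)chroman-3-carboxylic acid | OC(=O)[C@@H]1COc2cc(OCOC)c(Br)cc2C1
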